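The data were computed on assumed constants, noise included.

Q was the thing to count, and in the midnight and spring runs its molar amount took little notice of how much G was charged.

the same everywhere: X 200 mM (held)

| charge | G | remark | time |
|---|---|---|---|
| dawn | 0.24 M | run made earlier |  |
| midnight | 0.49 M | run made earlier |  |
| spring | 0.77 M | run made earlier |  |
| Sunday's | 0.25 M |  | 12 min |
| Monday's | 0.80 M |  | 25 min |

| run | time / min | Q / % | G / % |
|---|---|---|---|
| dawn | 2.50 | 6.4 | 70.0 |
| dawn | 5.00 | 15.3 | 45.9 |
| dawn | 8.00 | 23.7 | 29.3 |
| dawn | 10.0 | 29.2 | 21.2 |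
| dawn | 12.0 | 32.7 | 14.9 |
| midnight | 2.50 | 4.8 | 58.1 |
| midnight | 5.00 | 8.6 | 37.1 |
| midnight | 8.00 | 14.3 | 22.7 |
| midnight | 10.0 | 14.0 | 16.7 |
| midnight | 12.0 | 19.5 | 11.0 |
| spring | 2.50 | 2.8 | 47.9 |
| spring | 5.00 | 5.4 | 29.0 |
| spring | 8.00 | 8.1 | 18.3 |
| spring | 10.0 | 10.5 | 12.6 |
| spring | 12.0 | 12.5 | 10.0 |

(standard deviation of a reading: 1 percentage point)

- a species is counted by the G in it: one E or Z counts as two
- at the start none of J is dissolved
- reactions considered so far: X <-> J; G + J -> Q; G + Q -> E; 2 G -> Z

- the flask that ends with the higher amount of Q, in percent of the G charged, or "neither" when 2 percentage points or less lies between them (Sunday's / Monday's / neither)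
- final Q, as a percentage of the G charged, in Sunday's
- final Q, as a percentage of the G charged, in Monday's

At 12.0 min the midnight run held 0.0955 M of Q and the spring run 0.0963 M, although the spring run was charged with more G. So, as a working picture, I let dissolved X feed Q at a steady pace, read from the spring run as 0.00802 M/min. Then I folded the givens into one number:

Sunday's: pace × 12 min / 0.25 M = 38.5%

Monday's: pace × 25 min / 0.80 M = 25.1%

This is the gas share, the fraction of the charged G that this pace turns into Q in the time allowed.

Was one number enough? For the midnight run it gives 19.6% against a reading of 19.5%. For the dawn run it gives 40.1%, above the 32.7% read. Sunday's charge lies beside the dawn run's, so I scaled by that ratio: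

38.5% × 32.7% / 40.1% = 31.4%

Monday's needed more: its time is longer than the spring run's, and the spring run still had 10.0% of its G at 12.0 min. Late in that run, the readings gave Q 53.0% of the G lost, so:

pace × 12.0 min / 0.80 M + 53.0% × 10.0% = 17.3%

That is less than Monday's gas share. I committed to Sunday's, with 31.4% against 17.3% for Monday's.

The forecast gave 32% and 18%, near my figures, and named Sunday's: “Sunday's therefore ends clearly higher.”

The flask gave 33.0% in Sunday's and 16.8% in Monday's, so Sunday's ended higher.

    X ⇌ J, rate k1*(csat - [J]) (kL = 0.0735 /min)
    G + J → Q (k = 2.86 /M/min)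
    G + Q → E (k = 0.281 /M/min)
    2 G → Z (k = 0.264 /M/min)

Monday's held 0.32% of its G at the end, and left until 250 min it stood at 17.0% of Q. Sunday's gas share of 38.5% stood above its result, as the dawn run's had. A flask like Sunday's but charged with 0.62 M of G has a gas share of 15.5%, and at 12.0 min it held 14.9% of Q.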